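A direct plan would keep both benzene rings as bought and make only the furan: dihydroconiferyl alcohol A1 would be formylated ortho to its phenol to give salicylaldehyde A2.
A2 and acetovanillone A3 would be capped with MOM groups and condensed to chalcone A4; a trivalent iodine oxidant would shift ring A from the β- to the α-carbon to give keto acetal A5, and acid would unmask the phenols and close the furan.
Weakest would be the oxidative 1,2-aryl shift: a strong oxidant would meet two alkoxy-rich arenes and a free primary alcohol, and the whole skeleton would rest on one ring migrating cleanly.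
Next would be the closing deprotection and cyclodehydration: two MOM cleavages, acetal exchange, furan closure and aldehyde release would all have to finish in one flask on the most advanced material.
Third would be the protection and condensation, which would spend a carcinogenic alkylating agent on groups that add nothing to the skeleton and would depend on telling phenol from alcohol.

Plan of the new route:
The retrosynthesis leaves the furan intact and cuts ring A instead: C3a–C4, C4–C5 and C6–C7 in one benzannulation, then C7–C7a (carbene carbon on the furan α-carbon) and C2–C1' (furan to ring B).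
Ring B and the furan would be bought (benzyl-protected bromoguaiacol and furan-3-carbaldehyde, whose formyl carbon is already the C3 aldehyde of the target) and joined first; ring A would arise last, on the furan.
The enabling feature: in ring A the methoxy-bearing C7 is bonded to the furan α-carbon C7a, the only carbon substituent is the chain at C5, and C4 and C6 carry hydrogen. C7 with its OMe therefore maps onto a 2-furyl(methoxy)carbene carbon, C5–C6 onto the terminal alkyne of protected pent-4-yn-1-ol, and C4 onto one CO.
The surplus C4 oxygen that the CO brings would leave as its triflate in the same hydrogenolysis that frees the ring B phenol.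
No oxidant meets the electron-rich arenes, no aryl migration decides the skeleton, the aldehyde is carried as an acetal from the first step, and the last step is a plain hydrolysis, not a ring closure.

Key step: step 4

Remark: in step 4 the phenol is taken to stay bound to Cr(CO)3 until the work-up in air; compound 11 is listed as the free ligand.

Step 1
Reactants: 1 furan-3-carbaldehyde
Product: 2 2-(furan-3-yl)-1,3-dioxolane
Conditions: ethylene glycol (1.5 equiv), p-TsOH·H2O (1 mol%), benzene, reflux, azeotropic removal of water
Reagents that add atoms: ethane-1,2-diol, OCCO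
Why: Acid-catalysed acetalization masks the formyl group (the future C3 aldehyde) against the organolithium and chromium chemistry that follows; no stereocentre is formed.

Step 2
Reactants: 2 2-(furan-3-yl)-1,3-dioxolane; 3 1-(benzyloxy)-4-bromo-2-methoxybenzene
Product: 6 2-{2-[4-(benzyloxy)-3-methoxyphenyl]furan-3-yl}-1,3-dioxolane, via 2-lithiofuran 4 (not isolated), via furylzinc chloride 5 (not isolated)
Conditions: n-BuLi (1.1 equiv), THF, −78 to 0 °C; ZnCl2 (1.2 equiv), 0 °C to rt; 3 (0.9 equiv), Pd(PPh3)4 (3 mol%), THF, 55 °C
Reagents that add atoms: none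
Why: Directed α-lithiation (the acetal oxygens guide the base to C2, the α-carbon next to the substituent), transmetalation to zinc and Negishi cross-coupling should form the C2–aryl bond; no stereocentre is formed.

Step 3
Reactants: 6 2-{2-[4-(benzyloxy)-3-methoxyphenyl]furan-3-yl}-1,3-dioxolane
Product: 9 pentacarbonyl({5-[4-(benzyloxy)-3-methoxyphenyl]-4-(1,3-dioxolan-2-yl)furan-2-yl}(methoxy)methylidene)chromium, via 5-lithiofuran 7 (not isolated), via lithium acylchromate 8 (not isolated)
Conditions: n-BuLi (1.05 equiv), THF, −78 to −30 °C; Cr(CO)6 (1.05 equiv), −30 °C to rt; evaporate; Me3OBF4 (1.3 equiv), CH2Cl2, 0 °C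
Reagents that add atoms: hexacarbonylchromium Cr(CO)6, O=C=[Cr](=C=O)(=C=O)(=C=O)(=C=O)=C=O; trimethyloxonium tetrafluoroborate, C[O+](C)C.F[B-](F)(F)F
Why: Fischer carbene synthesis, in which the only remaining furan α-hydrogen is removed, the furyllithium adds to a CO ligand and the acylchromate is O-methylated, so that this carbon and its methoxy group become C7–OMe; no stereocentre is formed.

Step 4
Reactants: 9 pentacarbonyl({5-[4-(benzyloxy)-3-methoxyphenyl]-4-(1,3-dioxolan-2-yl)furan-2-yl}(methoxy)methylidene)chromium; 10 tert-butyldimethyl(pent-4-yn-1-yloxy)silane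
Product: 12 2-[4-(benzyloxy)-3-methoxyphenyl]-5-{3-[(tert-butyldimethylsilyl)oxy]propyl}-3-(1,3-dioxolan-2-yl)-7-methoxy-1-benzofuran-4-yl trifluoromethanesulfonate, via 4-hydroxybenzofuran 11 (not isolated)
Conditions: 10 (1.8 equiv), degassed THF (0.05 M), 55 °C, 16 h, argon; evaporate under argon; CH2Cl2, pyridine (4 equiv), Tf2O (1.3 equiv), −40 to 0 °C; then air, silica gel
Reagents that add atoms: trifluoromethanesulfonic anhydride, O=S(=O)(OS(=O)(=O)C(F)(F)F)C(F)(F)F
Why: Dötz benzannulation: thermal loss of one CO from the zerovalent chromium carbene 9 opens a site for the alkyne, which inserts with its unsubstituted carbon bonded to the carbene carbon; the vinylcarbene then inserts a CO ligand to a chromium-bound vinylketene, which closes onto the free furan β-carbon and tautomerizes to phenol 11. The closest known reaction type is the benzannulation of 2-furyl(alkoxy)carbene chromium complexes with terminal alkynes to 4-hydroxy-7-alkoxybenzofurans. Ring A is closed by a 6π-electrocyclization of the dienylketene (ketene carbon C4 onto C3a), after the insertions have made C6–C7 and C4–C5. No stereocentre is formed. The step needs regioselective alkyne insertion, secured by the size difference between hydrogen and the CH2 chain of a terminal alkyne (chain at C5 next to the new oxygen, hydrogen at C6), and closure at carbon, secured because the furan β-position carries hydrogen and the other α-position is blocked by ring B. The electron-rich hydroquinone monoether is not exposed to air but sulfonylated at once, which also turns the surplus C4 oxygen into a leaving group.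

Step 5
Reactants: 12 2-[4-(benzyloxy)-3-methoxyphenyl]-5-{3-[(tert-butyldimethylsilyl)oxy]propyl}-3-(1,3-dioxolan-2-yl)-7-methoxy-1-benzofuran-4-yl trifluoromethanesulfonate
Product: 13 4-[5-{3-[(tert-butyldimethylsilyl)oxy]propyl}-3-(1,3-dioxolan-2-yl)-7-methoxy-1-benzofuran-2-yl]-2-methoxyphenol
Conditions: H2 (3 atm), Pd(OH)2/C (10 mol% Pd), NaOAc (3 equiv), EtOAc–MeOH (4:1), rt
Reagents that add atoms: none
Why: Heterogeneous palladium hydrogenolysis, in which zerovalent palladium inserts into the C4–O bond of the aryl triflate and hydrogen cleaves the aryl–palladium species (acetate takes up the triflic acid) while the O-benzyl ether is cleaved on the same catalyst; the formyl group is still an acetal and the fully substituted furan C2=C3 bond should not be reduced; no stereocentre is formed.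

Step 6
Reactants: 13 4-[5-{3-[(tert-butyldimethylsilyl)oxy]propyl}-3-(1,3-dioxolan-2-yl)-7-methoxy-1-benzofuran-2-yl]-2-methoxyphenol
Product: 14 2-(4-hydroxy-3-methoxyphenyl)-5-(3-hydroxypropyl)-7-methoxy-1-benzofuran-3-carbaldehyde
Conditions: 2 M aq. HCl, THF, rt; aq. NaHCO3
Reagents that add atoms: water, O
Why: Acid-catalysed acetal hydrolysis (through an oxocarbenium ion stabilised by the 2-arylfuran) and protodesilylation of the primary silyl ether should release the aldehyde and the alcohol in one operation; the product is achiral.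

Compound list
1 | furan-3-carbaldehyde | O=Cc1ccoc1 | starting material
2 | 2-(furan-3-yl)-1,3-dioxolane | C1COC(O1)c1ccoc1 | intermediate
3 | 1-(benzyloxy)-4-bromo-2-methoxybenzene | COc1cc(Br)ccc1OCc1ccccc1 | starting material
4 | [3-(1,3-dioxolan-2-yl)furan-2-yl]lithium | [Li]c1occc1C1OCCO1 | intermediate (not isolated)
5 | chloro[3-(1,3-dioxolan-2-yl)furan-2-yl]zinc | Cl[Zn]c1occc1C1OCCO1 | intermediate (not isolated)
6 | 2-{2-[4-(benzyloxy)-3-methoxyphenyl]furan-3-yl}-1,3-dioxolane | COc1cc(ccc1OCc1ccccc1)-c1occc1C1OCCO1 | intermediate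
7 | {5-[4-(benzyloxy)-3-methoxyphenyl]-4-(1,3-dioxolan-2-yl)furan-2-yl}lithium | [Li]c1cc(C2OCCO2)c(-c2ccc(OCc3ccccc3)c(OC)c2)o1 | intermediate (not isolated)
8 | lithium pentacarbonyl({5-[4-(benzyloxy)-3-methoxyphenyl]-4-(1,3-dioxolan-2-yl)furan-2-yl}(oxido)methylidene)chromate | [Li+].[O-]C(=[Cr](=C=O)(=C=O)(=C=O)(=C=O)=C=O)c1cc(C2OCCO2)c(-c2ccc(OCc3ccccc3)c(OC)c2)o1 | intermediate (not isolated)
9 | pentacarbonyl({5-[4-(benzyloxy)-3-methoxyphenyl]-4-(1,3-dioxolan-2-yl)furan-2-yl}(methoxy)methylidene)chromium | COC(=[Cr](=C=O)(=C=O)(=C=O)(=C=O)=C=O)c1cc(C2OCCO2)c(-c2ccc(OCc3ccccc3)c(OC)c2)o1 | intermediate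
10 | tert-butyldimethyl(pent-4-yn-1-yloxy)silane | C#CCCCO[Si](C)(C)C(C)(C)C | starting material
11 | 2-[4-(benzyloxy)-3-methoxyphenyl]-5-{3-[(tert-butyldimethylsilyl)oxy]propyl}-3-(1,3-dioxolan-2-yl)-7-methoxy-1-benzofuran-4-ol | COc1cc(CCCO[Si](C)(C)C(C)(C)C)c(O)c2c(C3OCCO3)c(-c3ccc(OCc4ccccc4)c(OC)c3)oc12 | intermediate (not isolated)
12 | 2-[4-(benzyloxy)-3-methoxyphenyl]-5-{3-[(tert-butyldimethylsilyl)oxy]propyl}-3-(1,3-dioxolan-2-yl)-7-methoxy-1-benzofuran-4-yl trifluoromethanesulfonate | COc1cc(CCCO[Si](C)(C)C(C)(C)C)c(OS(=O)(=O)C(F)(F)F)c2c(C3OCCO3)c(-c3ccc(OCc4ccccc4)c(OC)c3)oc12 | intermediate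
13 | 4-[5-{3-[(tert-butyldimethylsilyl)oxy]propyl}-3-(1,3-dioxolan-2-yl)-7-methoxy-1-benzofuran-2-yl]-2-methoxyphenol | COc1cc(CCCO[Si](C)(C)C(C)(C)C)cc2c(C3OCCO3)c(-c3ccc(O)c(OC)c3)oc12 | intermediate
14 | 2-(4-hydroxy-3-methoxyphenyl)-5-(3-hydroxypropyl)-7-methoxy-1-benzofuran-3-carbaldehyde (achiral) | COc1cc(-c2oc3c(OC)cc(CCCO)cc3c2C=O)ccc1O | target

Total step count: 6. Longest linear sequence: 6 steps (1 → 2 → 6 → 9 → 12 → 13 → 14).

Steps most likely to fail

Step 4. The electron-rich, chromium-bound phenol may be lost by aerial oxidation to the quinone, or O-sulfonylation of the doubly flanked C4 hydroxyl may stall in the crude benzannulation mixture. The fallback sets out from 9 and 10 and comes back at 12. The benzannulation would be run with Ac2O (2 equiv) and Et3N (2 equiv) in the flask (THF, 55 °C), so that the phenol is acylated as it forms and is never free; decomplexation in air would give the air-stable 2-[4-(benzyloxy)-3-methoxyphenyl]-5-{3-[(tert-butyldimethylsilyl)oxy]propyl}-3-(1,3-dioxolan-2-yl)-7-methoxy-1-benzofuran-4-yl acetate F1. Methanolysis of the aryl acetate under argon (K2CO3, MeOH), exchange of the solvent for THF and triflation of the clean phenoxide with N-phenylbis(trifluoromethanesulfonimide) would then give 12.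

Step 5. C–O hydrogenolysis of the hindered triflate may remain incomplete, or the catalyst may be poisoned or over-reduce when both cleavages are asked of it at once. The fallback sets out from 12 and comes back at 13. A homogeneous hydride transfer (Pd(OAc)2 5 mol%, 1,3-bis(diphenylphosphino)propane, HCO2H, Et3N, DMF, 70 °C) would remove only the triflate and give {3-[2-(4-(benzyloxy)-3-methoxyphenyl)-3-(1,3-dioxolan-2-yl)-7-methoxy-1-benzofuran-5-yl]propoxy}(tert-butyl)dimethylsilane F2. A separate, mild debenzylation (H2 1 atm, Pd/C, EtOAc) would then give 13.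

Step 2. Metalation may occur in part at C5 instead of C2, or the zinc reagent may homocouple while oxidative addition of the electron-rich bromide is slow. The fallback sets out from 1 and 3 and comes back at 6. Palladium-catalysed direct C–H arylation of furan-3-carbaldehyde at C2, the position acidified by both the ring oxygen and the formyl group (Pd(OAc)2 5 mol%, PCy3·HBF4 10 mol%, pivalic acid 30 mol%, K2CO3, N,N-dimethylacetamide, 100 °C), would give 2-[4-(benzyloxy)-3-methoxyphenyl]furan-3-carbaldehyde F3. Acetalization as in step 1 (ethylene glycol, p-TsOH·H2O, benzene, reflux) would then give 6.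

Further compounds
F1 | step 4 | 2-[4-(benzyloxy)-3-methoxyphenyl]-5-{3-[(tert-butyldimethylsilyl)oxy]propyl}-3-(1,3-dioxolan-2-yl)-7-methoxy-1-benzofuran-4-yl acetate | COc1cc(CCCO[Si](C)(C)C(C)(C)C)c(OC(C)=O)c2c(C3OCCO3)c(-c3ccc(OCc4ccccc4)c(OC)c3)oc12
F2 | step 5 | {3-[2-(4-(benzyloxy)-3-methoxyphenyl)-3-(1,3-dioxolan-2-yl)-7-methoxy-1-benzofuran-5-yl]propoxy}(tert-butyl)dimethylsilane | COc1cc(CCCO[Si](C)(C)C(C)(C)C)cc2c(C3OCCO3)c(-c3ccc(OCc4ccccc4)c(OC)c3)oc12
F3 | step 2 | 2-[4-(benzyloxy)-3-methoxyphenyl]furan-3-carbaldehyde | COc1cc(ccc1OCc1ccccc1)-c1occc1C=O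
A1 | direct plan | 4-(3-hydroxypropyl)-2-methoxyphenol (dihydroconiferyl alcohol) | COc1cc(CCCO)ccc1O
A2 | direct plan | 2-hydroxy-5-(3-hydroxypropyl)-3-methoxybenzaldehyde | COc1cc(CCCO)cc(C=O)c1O
A3 | direct plan | 1-(4-hydroxy-3-methoxyphenyl)ethan-1-one (acetovanillone) | CC(=O)c1ccc(O)c(OC)c1
A4 | direct plan | (E)-3-[5-(3-hydroxypropyl)-3-methoxy-2-(methoxymethoxy)phenyl]-1-[3-methoxy-4-(methoxymethoxy)phenyl]prop-2-en-1-one | COCOc1ccc(cc1OC)C(=O)/C=C/c1cc(CCCO)cc(OC)c1OCOC
A5 | direct plan | 2-[5-(3-hydroxypropyl)-3-methoxy-2-(methoxymethoxy)phenyl]-3,3-dimethoxy-1-[3-methoxy-4-(methoxymethoxy)phenyl]propan-1-one (racemic) | COCOc1ccc(cc1OC)C(=O)C(C(OC)OC)c1cc(CCCO)cc(OC)c1OCOC
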